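**Strategy.** Both ester C–O bonds, C4–O and C5–O of the quinic acid ring, are disconnected at once to a cyclohexene carrying the C4=C5 double bond. A Prévost reaction with iodine and two equivalents of silver (E)-4-acetoxycinnamate adds the two coumarate units anti across C4=C5 and sets both stereocentres in one operation. It exploits the trans relationship of O4 and O5 on the six-membered ring and the equatorial preference of the C1 and C3 silyloxy groups. The precursor is tert-butyl (1R,3R)-1,3-bis(triethylsilyloxy)cyclohex-4-ene-1-carboxylate, reached by a dioxane-templated allylation and ring-closing metathesis; two deprotections finish the synthesis.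

Key step: step 10

**Remarks on the chemistry**
- Assumption: tert-butyl glyoxylate (2) is bought and distilled before use; otherwise one periodic acid cleavage of di-tert-butyl tartrate supplies it.
- Structure check: no stereochemical error was found in 10 or 16. C1 and C3 of 10 are both R, and 16 has O4 cis to O3 and O5 trans, as in the target. Quinic acid numbering is used for all ring compounds (by lowest locants 10 is a 1,5-bis(silyloxy)cyclohex-3-ene).
- Precursor design: O1 and O3 are kept as two separate triethylsilyl ethers. A free diol (through its hydrogen bond) or any cyclic group across O1/O3 would hold both oxygens axial, and that conformer leads to the 4,5-diepimer. The O3 group is kept no larger than triethylsilyl because a carboxylate must enter at the neighbouring C4. The carboxyl is a tert-butyl ester because a free acid or its silver salt would iodolactonise at once.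
- C1 is not set by adding an allyl nucleophile to a 4-hydroxy-2-oxo ester. Chelate control or internal delivery should place allyl trans to the C3 substituent on the O1···O3 ring, which is the C1 epimer. Allyl is instead introduced as an electrophile on a dioxane ester enolate, which places it cis.
- The ring-closing partner at C3 is a styryl group, lost as styrene. This allows a reliable catalyst-controlled enone reduction to set C3.
- The phenol acetates are removed while O1 and O3 are still silylated, so no hydroxyl sits next to an ester and acyl migration cannot occur.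

**Route**

Step 1
Reactants: 1 (E)-4-phenylbut-3-en-2-one; 2 tert-butyl glyoxylate
Product: 3 tert-butyl (2RS,5E)-2-hydroxy-4-oxo-6-phenylhex-5-enoate
Conditions: LiN(iPr)2 (1.05 equiv), THF, −78 °C; then 2, −78 °C; aq. NH4Cl at −78 °C
Reagents that add atoms: none
Why: Crossed aldol addition; the ketone has one enolisable position, so its kinetic lithium enolate should add cleanly to the non-enolisable aldehyde of 2, and the new carbinol centre is left racemic because step 4 erases it.

Step 2
Reactants: 3 tert-butyl (2RS,5E)-2-hydroxy-4-oxo-6-phenylhex-5-enoate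
Product: 4 tert-butyl (2RS,4R,5E)-2,4-dihydroxy-6-phenylhex-5-enoate
Conditions: (S)-2-methyl-CBS-oxazaborolidine (0.2 equiv), catecholborane (2.5 equiv), toluene, −78 °C; MeOH
Reagents that add atoms: none
Why: Corey–Bakshi–Shibata reduction; the catalyst treats styryl as the large and CH2 as the small group and should deliver hydride 1,2 to one face, setting the allylic carbinol as R (quinic acid C3), while the free hydroxyl only consumes one equivalent of catecholborane, whose borate has no hydride for internal delivery.

Step 3
Reactants: 4 tert-butyl (2RS,4R,5E)-2,4-dihydroxy-6-phenylhex-5-enoate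
Product: 5 tert-butyl (4RS,6R)-2,2-dimethyl-6-[(E)-2-phenylethenyl]-1,3-dioxane-4-carboxylate
Conditions: 2,2-dimethoxypropane, PPTS (cat.), CH2Cl2, rt
Reagents that add atoms: 2,2-dimethoxypropane, COC(C)(C)OC
Why: Acid-catalysed acetonide formation (transacetalisation) of the 1,3-diol; both C4 epimers are carried on because they give the same enolate.

Step 4
Reactants: 5 tert-butyl (4RS,6R)-2,2-dimethyl-6-[(E)-2-phenylethenyl]-1,3-dioxane-4-carboxylate; 6 allyl bromide
Product: 7 tert-butyl (4R,6R)-2,2-dimethyl-6-[(E)-2-phenylethenyl]-4-(prop-2-en-1-yl)-1,3-dioxane-4-carboxylate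
Conditions: LiN(iPr)2 (1.3 equiv), THF, −78 °C; DMPU, 6 (3 equiv), −78 to −40 °C
Reagents that add atoms: none
Why: Ester enolate alkylation on a 1,3-dioxane template; deprotonation removes the C4 stereocentre, and allyl bromide should enter equatorially because the axial trajectory is blocked by the axial C2 methyl group, so allyl ends cis to the equatorial styryl group with the ester axial, which is the quinic acid C1 configuration.

Step 5
Reactants: 7 tert-butyl (4R,6R)-2,2-dimethyl-6-[(E)-2-phenylethenyl]-4-(prop-2-en-1-yl)-1,3-dioxane-4-carboxylate
Product: 8 tert-butyl (2R,4R,5E)-2,4-dihydroxy-6-phenyl-2-(prop-2-en-1-yl)hex-5-enoate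
Conditions: PPTS (0.3 equiv), MeOH, rt
Reagents that add atoms: none
Why: Acid-catalysed transacetalisation to methanol (acetonide cleavage); the strained 4,4-disubstituted dioxane should open under conditions that leave the tert-butyl ester and the styryl carbinol alone, and a tert-butyl ester is slow to lactonise with the freed C4 hydroxyl.

Step 6
Reactants: 8 tert-butyl (2R,4R,5E)-2,4-dihydroxy-6-phenyl-2-(prop-2-en-1-yl)hex-5-enoate
Product: 9 tert-butyl (1R,3R)-1,3-dihydroxycyclohex-4-ene-1-carboxylate
Conditions: second-generation Grubbs catalyst (H2IMes)(PCy3)Cl2Ru=CHPh (3 mol %), CH2Cl2 (0.01 M), 40 °C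
Reagents that add atoms: none
Why: Ring-closing metathesis; the ruthenium alkylidene loads on the terminal allyl group and closes onto the styryl alkene, forming C4=C5 of the six-membered ring with loss of styrene, touching no stereocentre and giving a cis-diol that cannot lactonise because O3 is trans to the ester.

Step 7
Reactants: 9 tert-butyl (1R,3R)-1,3-dihydroxycyclohex-4-ene-1-carboxylate
Product: 10 tert-butyl (1R,3R)-1,3-bis(triethylsilyloxy)cyclohex-4-ene-1-carboxylate
Conditions: Et3SiOTf (3 equiv), 2,6-lutidine (4 equiv), CH2Cl2, −78 to 0 °C
Reagents that add atoms: triethylsilyl trifluoromethanesulfonate, CC[Si](CC)(CC)OS(=O)(=O)C(F)(F)F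
Why: Silylation with a silyl triflate, which is reactive enough for the hindered tertiary C1 hydroxyl; at low temperature the tert-butyl ester should not be attacked.

Step 8
Reactants: 11 p-coumaric acid
Product: 12 (E)-4-acetoxycinnamic acid
Conditions: Ac2O (2.5 equiv), pyridine, rt; then H2O
Reagents that add atoms: acetic anhydride, CC(=O)OC(C)=O
Why: O-Acetylation of the phenol (nucleophilic acyl substitution); the mixed anhydride at the carboxyl group is hydrolysed on work-up, and the acetate deactivates arene and alkene towards iodine in step 10.

Step 9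
Reactants: 12 (E)-4-acetoxycinnamic acid
Product: 13 silver (E)-4-acetoxycinnamate, AgO2CCH=CHC6H4OAc
Conditions: NaHCO3 (1.0 equiv), H2O, 0 °C; AgNO3 (1.0 equiv), H2O, dark; filter, dry over P2O5 in vacuo
Reagents that add atoms: AgNO3 (silver nitrate), [Ag+].[O-][N+](=O)[O-]
Why: Salt metathesis; the sodium carboxylate, made with a base too weak to cleave the aryl acetate, should precipitate as the water-insoluble silver carboxylate.

Step 10
Reactants: 10 tert-butyl (1R,3R)-1,3-bis(triethylsilyloxy)cyclohex-4-ene-1-carboxylate; 13 silver (E)-4-acetoxycinnamate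
Product: 16 tert-butyl ester of the 1,3-bis-O-(triethylsilyl) bis(aryl acetate) derivative of the target, via iodo ester 14 (not isolated), via dioxolanylium ion 15 (not isolated)
Conditions: 13 (2.2 equiv), I2 (1.05 equiv), benzene, 4 Å molecular sieves, dark, rt 2 h, then 80 °C
Reagents that add atoms: none
Why: Prévost reaction (silver carboxylate/iodine trans-diacyloxylation, a known alkene 1,2-difunctionalisation): 13 and I2 give the acyl hypoiodite, which transfers I+ to C4=C5, and the cinnamate counter-ion opens the iodonium ion anti to give 14; silver-assisted loss of iodide with backside attack of the ester carbonyl (5-exo-tet, the only ring closed, and a transient one) gives 15, which the second cinnamate opens with inversion, so two C–O bonds are formed and the dioxolane ring does not survive. The ring should react in the conformer that holds both triethylsilyloxy groups equatorial (the other half-chair puts them 1,3-diaxial), and each opening should follow the trans-diaxial rule in that conformer: C5–O is set by axial attack at C5 anti to iodine, and C4–O by double inversion at C4, the last attack being axial on the face of the silyloxy groups. Whichever face iodine takes first, diaxial opening in this conformer leads to the same diester, with O4 cis to O3 and O5 trans; only reaction through the diaxial-silyloxy conformer would give the 4,5-diepimer, and this sense of addition is the selectivity the step needs. The first opening may occur at either carbon, since both iodo esters collapse to one dioxolanylium ion on a given face, but the carbon at which that ion is opened decides the product. Chemoselectivity rests on the unconjugated ring alkene consuming the hypoiodite at room temperature in the dark, before the ester-conjugated, acetoxy-deactivated cinnamate double bonds or decarboxylation of the hypoiodite can compete.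

Step 11
Reactants: 16 tert-butyl ester of the 1,3-bis-O-(triethylsilyl) bis(aryl acetate) derivative of the target
Product: 17 tert-butyl ester of the 1,3-bis-O-(triethylsilyl) derivative of the target
Conditions: NH4OAc (10 equiv), MeOH/THF/H2O (4:2:1), rt
Reagents that add atoms: none
Why: Chemoselective ammonium acetate-promoted methanolysis of the aryl acetates, whose phenoxide leaving group makes them far more reactive than the two secondary alkyl cinnamates; with O1 and O3 still silylated, acyl migration has no free neighbouring hydroxyl to go to.

Step 12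
Reactants: 17 tert-butyl ester of the 1,3-bis-O-(triethylsilyl) derivative of the target
Product: 18 target
Conditions: CF3CO2H/H2O (9:1), 0 °C to rt; evaporation, reversed-phase chromatography
Reagents that add atoms: none
Why: Acidolysis; the triethylsilyl ethers are hydrolysed and the tert-butyl ester is cleaved by alkyl–oxygen fission with water trapping the tert-butyl cation, while cinnamate esters are stable to acid and acid should not promote acyl migration on this time scale.

**Compound list**

1 | (E)-4-phenylbut-3-en-2-one | CC(=O)/C=C/c1ccccc1 | starting material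
2 | tert-butyl glyoxylate | O=CC(=O)OC(C)(C)C | starting material
3 | tert-butyl (2RS,5E)-2-hydroxy-4-oxo-6-phenylhex-5-enoate | O=C(/C=C/c1ccccc1)CC(O)C(=O)OC(C)(C)C | intermediate
4 | tert-butyl (2RS,4R,5E)-2,4-dihydroxy-6-phenylhex-5-enoate | O[C@@H](/C=C/c1ccccc1)CC(O)C(=O)OC(C)(C)C | intermediate
5 | tert-butyl (4RS,6R)-2,2-dimethyl-6-[(E)-2-phenylethenyl]-1,3-dioxane-4-carboxylate | CC1(C)OC(C(=O)OC(C)(C)C)C[C@H](/C=C/c2ccccc2)O1 | intermediate
6 | allyl bromide | C=CCBr | starting material
7 | tert-butyl (4R,6R)-2,2-dimethyl-6-[(E)-2-phenylethenyl]-4-(prop-2-en-1-yl)-1,3-dioxane-4-carboxylate (allyl cis to styryl) | CC1(C)O[C@@](CC=C)(C(=O)OC(C)(C)C)C[C@H](/C=C/c2ccccc2)O1 | intermediate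
8 | tert-butyl (2R,4R,5E)-2,4-dihydroxy-6-phenyl-2-(prop-2-en-1-yl)hex-5-enoate | O[C@@H](/C=C/c1ccccc1)C[C@@](O)(C(=O)OC(C)(C)C)CC=C | intermediate
9 | tert-butyl (1R,3R)-1,3-dihydroxycyclohex-4-ene-1-carboxylate (hydroxyls cis) | C1=C[C@H](O)C[C@@](O)(C(=O)OC(C)(C)C)C1 | intermediate
10 | tert-butyl (1R,3R)-1,3-bis(triethylsilyloxy)cyclohex-4-ene-1-carboxylate (silyloxy groups cis) | C1=C[C@H](O[Si](CC)(CC)CC)C[C@@](O[Si](CC)(CC)CC)(C(=O)OC(C)(C)C)C1 | intermediate
11 | p-coumaric acid | OC(=O)/C=C/c1ccc(O)cc1 | starting material
12 | (E)-4-acetoxycinnamic acid | CC(=O)Oc1ccc(/C=C/C(=O)O)cc1 | intermediate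
13 | silver (E)-4-acetoxycinnamate, AgO2CCH=CHC6H4OAc | CC(=O)Oc1ccc(/C=C/C(=O)[O-])cc1.[Ag+] | intermediate
14 | tert-butyl 5-O-[(E)-4-acetoxycinnamoyl]-4-deoxy-4-iodo-1,3-bis-O-(triethylsilyl)quinate (iodine cis to the C3 silyloxy group, trans to the C5 ester) | I[C@@H]1[C@H](O[Si](CC)(CC)CC)C[C@@](O[Si](CC)(CC)CC)(C(=O)OC(C)(C)C)C[C@H]1OC(=O)/C=C/c1ccc(OC(C)=O)cc1 | intermediate
15 | 2-[(E)-2-(4-acetoxyphenyl)ethenyl]-1,3-dioxolan-2-ylium ion cis-fused at C4–C5 on the face opposite the two silyloxy groups (4-acetoxycinnamate counter-ion) | CC(=O)Oc1ccc(/C=C/[C+]2O[C@H]3[C@H](O[Si](CC)(CC)CC)C[C@@](O[Si](CC)(CC)CC)(C(=O)OC(C)(C)C)C[C@H]3O2)cc1 | intermediate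
16 | tert-butyl ester of the 1,3-bis-O-(triethylsilyl) bis(aryl acetate) derivative of the target | O=C(/C=C/c1ccc(OC(C)=O)cc1)O[C@@H]1[C@H](O[Si](CC)(CC)CC)C[C@@](O[Si](CC)(CC)CC)(C(=O)OC(C)(C)C)C[C@H]1OC(=O)/C=C/c1ccc(OC(C)=O)cc1 | intermediate
17 | tert-butyl ester of the 1,3-bis-O-(triethylsilyl) derivative of the target | O=C(/C=C/c1ccc(O)cc1)O[C@@H]1[C@H](O[Si](CC)(CC)CC)C[C@@](O[Si](CC)(CC)CC)(C(=O)OC(C)(C)C)C[C@H]1OC(=O)/C=C/c1ccc(O)cc1 | intermediate
18 | target | O=C(/C=C/c1ccc(O)cc1)O[C@@H]1[C@H](O)C[C@@](O)(C(=O)O)C[C@H]1OC(=O)/C=C/c1ccc(O)cc1 | target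

**Totals.** 12 steps in all; longest linear sequence 10 steps (steps 1–7, then 10–12).

**Steps most likely to fail**

1. Step 10. The ring may react through the half-chair with diaxial silyloxy groups, which gives the 4,5-diepimeric trans-diester. The axial tert-butyl ester carbonyl may also capture the iodonium or dioxolanylium ion at C5 (lactonisation with loss of the tert-butyl group), or the hypoiodite may be lost by decarboxylative iodination. Fallback, setting out from 9: hydroxyl-directed peracid epoxidation (3-chloroperbenzoic acid, CH2Cl2, 0 °C; the C3 and C1 hydroxyls lie on the same face) should give the all-cis epoxy diol F1. Silylation as in step 7 gives the bis-silyl epoxide F2. Heating F2 with 12 and a catalytic amount of its tetrabutylammonium salt (toluene, 90 °C) should open the epoxide trans-diaxially at C5, the carbon remote from the C3–O bond, to give the C4-hydroxy C5-ester F3. Steglich esterification of F3 with 12 (dicyclohexylcarbodiimide, 4-dimethylaminopyridine, CH2Cl2) comes back to the route at 16.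

2. Step 4. Facial selectivity in the alkylation of the dioxane ester enolate may be insufficient, or formation of the quaternary centre may be sluggish. Fallback, setting out from 1: allylmagnesium bromide (CH2=CHCH2MgBr) and di-tert-butyl oxalate at −78 °C give tert-butyl 2-oxopent-4-enoate F4. The lithium enolate of 1 (as in step 1) adds to the ketone of F4 to give the racemic tertiary aldol F5. Reduction as in step 2 sets the carbinol as R and gives 8 together with its C2 epimer F6, which is removed by chromatography at the cost of half the material. The route is rejoined at 8.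

3. Step 11. Methanolysis of one of the cinnamate esters may compete while the aryl acetates are being cleaved. Fallback, setting out from 16: the acid-labile groups are removed first (CF3CO2H/H2O as in step 12) to give the target's bis(aryl acetate) F7. Its aryl acetates are then hydrolysed under acid catalysis (aqueous HCl 1 M/THF, rt), where acyl migration is slow. The route is rejoined at 18.

**Further compounds**

F1 | step 10 | tert-butyl 4,5-epoxy-1,3-dihydroxycyclohexane-1-carboxylate, epoxide oxygen cis to both hydroxyls, C1 and C3 as in 9 | O1[C@@H]2[C@H](O)C[C@@](O)(C(=O)OC(C)(C)C)C[C@H]12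
F2 | step 10 | tert-butyl 4,5-epoxy-1,3-bis(triethylsilyloxy)cyclohexane-1-carboxylate, epoxide oxygen cis to both silyloxy groups | O1[C@@H]2[C@H](O[Si](CC)(CC)CC)C[C@@](O[Si](CC)(CC)CC)(C(=O)OC(C)(C)C)C[C@H]12
F3 | step 10 | tert-butyl 5-O-[(E)-4-acetoxycinnamoyl]-1,3-bis-O-(triethylsilyl)quinate | O[C@@H]1[C@H](O[Si](CC)(CC)CC)C[C@@](O[Si](CC)(CC)CC)(C(=O)OC(C)(C)C)C[C@H]1OC(=O)/C=C/c1ccc(OC(C)=O)cc1
F4 | step 4 | tert-butyl 2-oxopent-4-enoate | C=CCC(=O)C(=O)OC(C)(C)C
F5 | step 4 | tert-butyl (2RS,5E)-2-hydroxy-4-oxo-6-phenyl-2-(prop-2-en-1-yl)hex-5-enoate | O=C(/C=C/c1ccccc1)CC(O)(CC=C)C(=O)OC(C)(C)C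
F6 | step 4 | tert-butyl (2S,4R,5E)-2,4-dihydroxy-6-phenyl-2-(prop-2-en-1-yl)hex-5-enoate | O[C@@H](/C=C/c1ccccc1)C[C@](O)(C(=O)OC(C)(C)C)CC=C
F7 | step 11 | bis(aryl acetate) of the target | O=C(/C=C/c1ccc(OC(C)=O)cc1)O[C@@H]1[C@H](O)C[C@@](O)(C(=O)O)C[C@H]1OC(=O)/C=C/c1ccc(OC(C)=O)cc1
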